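**Plan**

1. Retrosynthesis: the flavan units are lettered A (catechin end) to D. The C4(unit B)–C8(unit C) bond is cut first (C4 cation of unit B plus an epicatechin-(4β→8)-epicatechin dimer), then the pyran ring of unit B through O1–C2 and C3–C4, then the C4(unit A)–aryl bond.
2. Enabling feature: in unit B the pyran oxygen O1 sits on C8a of a phloroglucinol ring next to C4a, so O1=C8a–C4a=C4 can be unmasked from a salicylaldehyde acetal as a 4-methoxy o-quinone methide (a 1-oxadiene). C2=C3 with its catechol ring and O3 is then a (Z)-styryl acetate.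
3. Forward: the catechin C4 cation of unit A is attached para to the masked oxygen of a phloroglucinol ether, which fixes the 4→6 link by construction. The phenol is ortho-formylated, an oxa-[4+2] closes the pyran ring of unit B, and the 4-methoxy group it leaves is the leaving group for union with the lower dimer.
4. Stereochemistry: units A, C and D come from (+)-catechin and (−)-epicatechin. Each interflavan bond forms trans to O3 (acetoxy participation, or attack anti to the cis 2-aryl/3-oxygen pair). C2 and C3 of unit B come from the Z alkene (cis) and a chiral Brønsted acid (absolute sense).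
5. Finish: methanolysis of two acetates, then hydrogenolysis of sixteen benzyl ethers.

Key step: step 10

Convention: in every unit α is the face of the pyran ring that carries the 2-aryl group and β is the other face; locants are the usual flavan locants within each unit.

Assumption: the binaphthyl N-triflylphosphoramide is used as the antipode that sends the dienophile to the face giving 2R,3R in unit B; the stereocentres of unit A are remote from the oxadiene and should exert no real bias.

**Route**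

Step 1
Reactants: 1 (+)-catechin
Product: 2 5,7,3',4'-tetra-O-benzyl-(+)-catechin (3-OH free)
Conditions: BnBr, K2CO3, DMF, 0 °C to rt
Reagents that add atoms: benzyl bromide BrCc1ccccc1
Why: Williamson etherification of the four phenols in the presence of the much less acidic secondary alcohol; no stereocentre is touched.

Step 2
Reactants: 2 5,7,3',4'-tetra-O-benzyl-(+)-catechin
Product: 3 5,7,3',4'-tetra-O-benzyl-4β-(2-ethoxyethoxy)catechin (alkoxy group cis to the 3-OH but trans to the 2-aryl group)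
Conditions: DDQ, 2-ethoxyethanol, CH2Cl2, rt
Reagents that add atoms: 2-ethoxyethanol CCOCCO
Why: DDQ benzylic oxidation at C4 gives the cation stabilised by the 5,7-dioxygenated ring, which the alcohol captures on the face opposite the 2-aryl group; the C4 configuration is of no consequence because it is ionised again in step 5.

Step 3
Reactants: 3 5,7,3',4'-tetra-O-benzyl-4β-(2-ethoxyethoxy)catechin
Product: 4 3-O-acetyl-5,7,3',4'-tetra-O-benzyl-4β-(2-ethoxyethoxy)catechin
Conditions: Ac2O, pyridine, DMAP (cat.), rt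
Reagents that add atoms: acetic anhydride CC(=O)OC(C)=O
Why: DMAP-catalysed acylation of the secondary alcohol installs the participating group for step 5 and protects O3 for the steps after it.

Step 4
Reactants: 5 3,5-bis(benzyloxy)phenol
Product: 6 [3,5-bis(benzyloxy)phenoxy]triisopropylsilane
Conditions: TIPSCl, imidazole, DMF, rt
Reagents that add atoms: triisopropylsilyl chloride CC(C)[Si](Cl)(C(C)C)C(C)C
Why: silylation of the phenol marks the oxygen that becomes O1 of unit B and places a bulky group next to both ortho carbons.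

Step 5
Reactants: 4 3-O-acetyl-5,7,3',4'-tetra-O-benzyl-4β-(2-ethoxyethoxy)catechin; 6 [3,5-bis(benzyloxy)phenoxy]triisopropylsilane
Product: 7 3-O-acetyl-5,7,3',4'-tetra-O-benzylcatechin carrying at C4 on the α face (trans to the 3-acetoxy group) a 2,6-bis(benzyloxy)-4-(triisopropylsilyloxy)phenyl group
Conditions: TMSOTf (0.2 equiv), 6 (3 equiv), CH2Cl2, −78 °C
Reagents that add atoms: none
Why: Friedel–Crafts alkylation through the C4 cation, in which the β-oriented 3-acetoxy group bridges to C4 as a 1,3-dioxolan-2-ylium ion so that the arene enters on the α face (3,4-trans), and in which the arene should react at the carbon between its two benzyloxy groups because both other positions are shielded by the silyl ether.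

Step 6
Reactants: 7 the 4α-aryl catechin silyl ether
Product: 8 3-O-acetyl-5,7,3',4'-tetra-O-benzylcatechin carrying at C4 (α) a 2,6-bis(benzyloxy)-4-hydroxyphenyl group
Conditions: TBAF, AcOH, THF, 0 °C
Reagents that add atoms: none
Why: fluoride cleaves the aryl silyl ether, and the acetic acid buffer keeps the phenoxide from attacking the acetate.

Step 7
Reactants: 8 the 4α-aryl catechin phenol
Product: 10 3-O-acetyl-5,7,3',4'-tetra-O-benzylcatechin carrying at C4 (α) a 2,6-bis(benzyloxy)-3-formyl-4-hydroxyphenyl group, via hydroxymethylphenol 9 (not isolated)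
Conditions: MgCl2, Et3N, paraformaldehyde, THF, reflux; then aq. HCl
Reagents that add atoms: formaldehyde (as paraformaldehyde) C=O
Why: ortho-formylation of the aryloxymagnesium chloride (ArOMgCl) formed in situ (Casnati–Skattebøl type: ortho-hydroxymethylation, then hydride transfer to a second formaldehyde), regiospecific because the para position is occupied and the two ortho positions are equivalent.

Step 8
Reactants: 11 3,4-bis(benzyloxy)benzaldehyde
Product: 12 1,2-bis(benzyloxy)-4-ethynylbenzene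
Conditions: dimethyl (1-diazo-2-oxopropyl)phosphonate, K2CO3, MeOH/THF, rt
Reagents that add atoms: dimethyl (1-diazo-2-oxopropyl)phosphonate CC(=O)C(=[N+]=[N-])P(=O)(OC)OC
Why: Seyferth–Gilbert homologation with the Ohira–Bestmann reagent converts the aldehyde into the terminal alkyne under mild base.

Step 9
Reactants: 12 1,2-bis(benzyloxy)-4-ethynylbenzene
Product: 13 (Z)-2-[3,4-bis(benzyloxy)phenyl]ethenyl acetate
Conditions: AcOH, [RuCl2(p-cymene)]2 (1 mol %), P(4-ClC6H4)3, DMAP, toluene, 60 °C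
Reagents that add atoms: acetic acid CC(=O)O
Why: anti-Markovnikov addition of a carboxylic acid to a terminal aryl alkyne, catalysed by [RuCl2(p-cymene)]2 through a vinylidene complex, a reaction type that gives the Z enol ester.

Step 10
Reactants: 10 the 4α-aryl catechin salicylaldehyde; 13 (Z)-2-[3,4-bis(benzyloxy)phenyl]ethenyl acetate
Product: 16 the A–B dimer in which C4 of 3-O-acetyl-tetra-O-benzylcatechin is bonded (α) to C6 of 3-O-acetyl-5,7,3',4'-tetra-O-benzyl-4α-methoxyepicatechin (2-aryl/3-acetoxy/4-methoxy all cis in unit B), via dimethyl acetal 14 (not isolated), via o-quinone methide 15 (not isolated)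
Conditions: HC(OMe)3 (3 equiv), 3,3'-bis(2,4,6-triisopropylphenyl)-1,1'-binaphthyl-2,2'-diyl N-(trifluoromethylsulfonyl)phosphoramide (10 mol %; antipode chosen to give 2R,3R in unit B), 5 Å MS, CH2Cl2, 0 °C; then 13 (2 equiv), −40 °C
Reagents that add atoms: trimethyl orthoformate COC(OC)OC
Why: Proposed new method: the acid turns acetal 14 into the 4-methoxy o-quinone methide 15 (its protonated form is a 2-hydroxybenzylic oxocarbenium ion held to the chiral phosphoramide anion by the phenolic O–H···O bond and by ion pairing), and the electron-rich styrene 13 adds to this 1-oxadiene in an asynchronous inverse-electron-demand oxa-[4+2] in which the C3–C4 bond leads and the O1–C2 bond follows; the closest known reactions are the chiral Brønsted acid-catalysed [4+2] cycloadditions of in situ o-quinone methides with styrenes and the acid-mediated salicylaldehyde/orthoformate/styrene synthesis of 4-alkoxyflavans, neither of which has been shown with a β-acyloxystyrene. The one ring that closes is the dihydropyran of unit B (O1, C2, C3, C4, C4a, C8a), formed as a [4+2] cycloaddition across O1 and C4, which in the stepwise limit is a six-membered closure of the phenol oxygen onto the C2 benzylic cation. Regiochemistry follows from the polarisation of 13: the acetoxy oxygen is tied up in ester resonance, so the 4-benzyloxyphenyl group decides, C3 is the nucleophilic carbon and C2 carries the developing benzylic cation that O1 captures. C2 and C3 should become cis because both bonds form on one face of the Z alkene before the short-lived C2 cation can rotate, C4 should come out cis to both through the endo orientation (aryl over the dienone ring) and is erased in step 14, and the absolute sense at C2 and C3 is set by the catalyst, which blocks one face of the bound oxadiene. The step also needs chemoselectivity between the acetal and the 4-methoxy group of the product, which the weak acid should secure because only the doubly oxygenated acetal carbon ionises at −40 °C.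

Step 11
Reactants: 17 (−)-epicatechin
Product: 18 5,7,3',4'-tetra-O-benzyl-(−)-epicatechin (3-OH free)
Conditions: BnBr, K2CO3, DMF, 0 °C to rt
Reagents that add atoms: benzyl bromide BrCc1ccccc1
Why: Williamson etherification of the four phenols, as in step 1.

Step 12
Reactants: 18 5,7,3',4'-tetra-O-benzyl-(−)-epicatechin
Product: 19 5,7,3',4'-tetra-O-benzyl-4β-(2-ethoxyethoxy)epicatechin (alkoxy group trans to both the 3-OH and the 2-aryl group)
Conditions: DDQ, 2-ethoxyethanol, CH2Cl2, rt
Reagents that add atoms: 2-ethoxyethanol CCOCCO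
Why: DDQ benzylic oxidation at C4 with capture of the cation by the alcohol, as in step 2.

Step 13
Reactants: 19 5,7,3',4'-tetra-O-benzyl-4β-(2-ethoxyethoxy)epicatechin; 18 5,7,3',4'-tetra-O-benzyl-(−)-epicatechin
Product: 20 octa-O-benzyl epicatechin-(4β→8)-epicatechin (both 3-OH free)
Conditions: TMSOTf (cat.), 18 (4 equiv), CH2Cl2, −78 °C
Reagents that add atoms: none
Why: Friedel–Crafts alkylation in which C8 of 18, the most reactive arene carbon of a benzylated flavan-3-ol, attacks the C4 cation on the β face, anti to the cis 2-aryl and 3-hydroxy groups, while the excess of 18 suppresses further chain growth.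

Step 14
Reactants: 16 the A–B dimer with the 4α-methoxy group in unit B; 20 octa-O-benzyl epicatechin-(4β→8)-epicatechin
Product: 21 hexadeca-O-benzyl bis(3-O-acetate) derivative of the target (O3 acetylated on units A and B but free on units C and D)
Conditions: TMSOTf (0.5 equiv), 20 (3 equiv), CH2Cl2, −78 to −40 °C
Reagents that add atoms: none
Why: Friedel–Crafts alkylation in which TMSOTf ionises the 4-methoxy group of unit B, the α-oriented 3-acetoxy group bridges to C4 as a 1,3-dioxolan-2-ylium ion on the face that also carries the 2-aryl group, and C8 of the upper unit of 20 therefore enters on the β face to give the 3,4-trans bond.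

Step 15
Reactants: 21 the hexadecabenzyl tetramer diacetate
Product: 22 hexadeca-O-benzyl derivative of the target (all four 3-OH free)
Conditions: NaOMe (cat.), MeOH/THF, rt
Reagents that add atoms: none
Why: Zemplén transesterification removes both secondary acetates without touching benzyl ethers or interflavan bonds.

Step 16
Reactants: 22 the hexadecabenzyl tetramer tetraol
Product: 23 target (CNP0228086.1)
Conditions: H2 (1 atm), Pd(OH)2/C, THF/MeOH/H2O, rt
Reagents that add atoms: none
Why: hydrogenolysis of the sixteen benzyl ethers under neutral conditions leaves the acid- and base-sensitive interflavan bonds and all stereocentres intact.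

**Compound list**

1 | (+)-catechin | Oc1cc(O)c2c(c1)O[C@H](c1ccc(O)c(O)c1)[C@@H](O)C2 | starting material
2 | 5,7,3',4'-tetra-O-benzyl-(+)-catechin | O(Cc5ccccc5)c1cc(OCc5ccccc5)c2c(c1)O[C@H](c1ccc(OCc5ccccc5)c(OCc5ccccc5)c1)[C@@H](O)C2 | intermediate
3 | 5,7,3',4'-tetra-O-benzyl-4β-(2-ethoxyethoxy)catechin | O(Cc5ccccc5)c1cc(OCc5ccccc5)c2c(c1)O[C@H](c1ccc(OCc5ccccc5)c(OCc5ccccc5)c1)[C@@H](O)[C@H]2OCCOCC | intermediate
4 | 3-O-acetyl-5,7,3',4'-tetra-O-benzyl-4β-(2-ethoxyethoxy)catechin | O(Cc5ccccc5)c1cc(OCc5ccccc5)c2c(c1)O[C@H](c1ccc(OCc5ccccc5)c(OCc5ccccc5)c1)[C@@H](OC(C)=O)[C@H]2OCCOCC | intermediate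
5 | 3,5-bis(benzyloxy)phenol | Oc1cc(OCc2ccccc2)cc(OCc2ccccc2)c1 | starting material
6 | [3,5-bis(benzyloxy)phenoxy]triisopropylsilane | CC(C)[Si](Oc1cc(OCc2ccccc2)cc(OCc2ccccc2)c1)(C(C)C)C(C)C | intermediate
7 | 3-O-acetyl-tetra-O-benzylcatechin with 4α-[2,6-bis(benzyloxy)-4-(triisopropylsilyloxy)phenyl] | O(Cc5ccccc5)c1cc(OCc5ccccc5)c2c(c1)O[C@H](c1ccc(OCc5ccccc5)c(OCc5ccccc5)c1)[C@@H](OC(C)=O)[C@@H]2c1c(OCc5ccccc5)cc(O[Si](C(C)C)(C(C)C)C(C)C)cc1OCc5ccccc5 | intermediate
8 | 3-O-acetyl-tetra-O-benzylcatechin with 4α-[2,6-bis(benzyloxy)-4-hydroxyphenyl] | O(Cc5ccccc5)c1cc(OCc5ccccc5)c2c(c1)O[C@H](c1ccc(OCc5ccccc5)c(OCc5ccccc5)c1)[C@@H](OC(C)=O)[C@@H]2c1c(OCc5ccccc5)cc(O)cc1OCc5ccccc5 | intermediate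
9 | 3-O-acetyl-tetra-O-benzylcatechin with 4α-[2,6-bis(benzyloxy)-4-hydroxy-3-(hydroxymethyl)phenyl] (not isolated) | O(Cc5ccccc5)c1cc(OCc5ccccc5)c2c(c1)O[C@H](c1ccc(OCc5ccccc5)c(OCc5ccccc5)c1)[C@@H](OC(C)=O)[C@@H]2c1c(OCc5ccccc5)c(CO)c(O)cc1OCc5ccccc5 | intermediate
10 | 3-O-acetyl-tetra-O-benzylcatechin with 4α-[2,6-bis(benzyloxy)-3-formyl-4-hydroxyphenyl] | O(Cc5ccccc5)c1cc(OCc5ccccc5)c2c(c1)O[C@H](c1ccc(OCc5ccccc5)c(OCc5ccccc5)c1)[C@@H](OC(C)=O)[C@@H]2c1c(OCc5ccccc5)c(C=O)c(O)cc1OCc5ccccc5 | intermediate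
11 | 3,4-bis(benzyloxy)benzaldehyde | O=Cc1ccc(OCc2ccccc2)c(OCc2ccccc2)c1 | starting material
12 | 1,2-bis(benzyloxy)-4-ethynylbenzene | C#Cc1ccc(OCc2ccccc2)c(OCc2ccccc2)c1 | intermediate
13 | (Z)-2-[3,4-bis(benzyloxy)phenyl]ethenyl acetate | CC(=O)O/C=C\c1ccc(OCc2ccccc2)c(OCc2ccccc2)c1 | intermediate
14 | dimethyl acetal of 10 (not isolated) | O(Cc5ccccc5)c1cc(OCc5ccccc5)c2c(c1)O[C@H](c1ccc(OCc5ccccc5)c(OCc5ccccc5)c1)[C@@H](OC(C)=O)[C@@H]2c1c(OCc5ccccc5)c(C(OC)OC)c(O)cc1OCc5ccccc5 | intermediate
15 | 4-methoxy o-quinone methide from 14, (E)-6-(methoxymethylidene)cyclohexa-2,4-dienone form (not isolated) | O(Cc5ccccc5)c1cc(OCc5ccccc5)c2c(c1)O[C@H](c1ccc(OCc5ccccc5)c(OCc5ccccc5)c1)[C@@H](OC(C)=O)[C@@H]2C1=C(OCc5ccccc5)/C(=C\OC)C(=O)C=C1OCc5ccccc5 | intermediate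
16 | 3-O-acetyl-tetra-O-benzylcatechin-(4α→6)-[3-O-acetyl-5,7,3',4'-tetra-O-benzyl-4α-methoxyepicatechin] | O(Cc5ccccc5)c1cc(OCc5ccccc5)c2c(c1)O[C@H](c1ccc(OCc5ccccc5)c(OCc5ccccc5)c1)[C@@H](OC(C)=O)[C@@H]2c1c(OCc5ccccc5)cc2c(c1OCc5ccccc5)[C@@H](OC)[C@@H](OC(C)=O)[C@@H](c1ccc(OCc5ccccc5)c(OCc5ccccc5)c1)O2 | intermediate
17 | (−)-epicatechin | Oc1cc(O)c2c(c1)O[C@H](c1ccc(O)c(O)c1)[C@H](O)C2 | starting material
18 | 5,7,3',4'-tetra-O-benzyl-(−)-epicatechin | O(Cc5ccccc5)c1cc(OCc5ccccc5)c2c(c1)O[C@H](c1ccc(OCc5ccccc5)c(OCc5ccccc5)c1)[C@H](O)C2 | intermediate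
19 | 5,7,3',4'-tetra-O-benzyl-4β-(2-ethoxyethoxy)epicatechin | O(Cc5ccccc5)c1cc(OCc5ccccc5)c2c(c1)O[C@H](c1ccc(OCc5ccccc5)c(OCc5ccccc5)c1)[C@H](O)[C@H]2OCCOCC | intermediate
20 | octa-O-benzyl epicatechin-(4β→8)-epicatechin | O(Cc5ccccc5)c1cc(OCc5ccccc5)c2c(c1)O[C@H](c1ccc(OCc5ccccc5)c(OCc5ccccc5)c1)[C@H](O)[C@H]2c1c(OCc5ccccc5)cc(OCc5ccccc5)c3c1O[C@H](c1ccc(OCc5ccccc5)c(OCc5ccccc5)c1)[C@H](O)C3 | intermediate
21 | hexadeca-O-benzyl tetramer, 3-O-acetyl on units A and B, 3-OH free on units C and D | O(Cc5ccccc5)c1cc(OCc5ccccc5)c2c(c1)O[C@H](c1ccc(OCc5ccccc5)c(OCc5ccccc5)c1)[C@@H](OC(C)=O)[C@@H]2c1c(OCc5ccccc5)cc2c(c1OCc5ccccc5)[C@H](c1c(OCc5ccccc5)cc(OCc5ccccc5)c3c1O[C@H](c1ccc(OCc5ccccc5)c(OCc5ccccc5)c1)[C@H](O)[C@H]3c1c(OCc5ccccc5)cc(OCc5ccccc5)c3c1O[C@H](c1ccc(OCc5ccccc5)c(OCc5ccccc5)c1)[C@H](O)C3)[C@@H](OC(C)=O)[C@@H](c1ccc(OCc5ccccc5)c(OCc5ccccc5)c1)O2 | intermediate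
22 | hexadeca-O-benzyl tetramer, all 3-OH free | O(Cc5ccccc5)c1cc(OCc5ccccc5)c2c(c1)O[C@H](c1ccc(OCc5ccccc5)c(OCc5ccccc5)c1)[C@@H](O)[C@@H]2c1c(OCc5ccccc5)cc2c(c1OCc5ccccc5)[C@H](c1c(OCc5ccccc5)cc(OCc5ccccc5)c3c1O[C@H](c1ccc(OCc5ccccc5)c(OCc5ccccc5)c1)[C@H](O)[C@H]3c1c(OCc5ccccc5)cc(OCc5ccccc5)c3c1O[C@H](c1ccc(OCc5ccccc5)c(OCc5ccccc5)c1)[C@H](O)C3)[C@@H](O)[C@@H](c1ccc(OCc5ccccc5)c(OCc5ccccc5)c1)O2 | intermediate
23 | target | Oc1cc(O)c2c(c1)O[C@H](c1ccc(O)c(O)c1)[C@@H](O)[C@@H]2c1c(O)cc2c(c1O)[C@H](c1c(O)cc(O)c3c1O[C@H](c1ccc(O)c(O)c1)[C@H](O)[C@H]3c1c(O)cc(O)c3c1O[C@H](c1ccc(O)c(O)c1)[C@H](O)C3)[C@@H](O)[C@@H](c1ccc(O)c(O)c1)O2 | target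

**Summary**

Total step count: 16. Longest linear sequence: 10 steps (steps 1, 2, 3, 5, 6, 7, 10, 14, 15, 16).

Steps most likely to fail:

Step 10. The chiral acid may discriminate the two faces poorly on so large a substrate. The addition may also turn stepwise, so that the C2 benzylic cation rotates before ring closure and the 2,3-cis relationship is lost. The enol acetate may be consumed by the methanol that is released, and the oxocarbenium ion may be captured by the electron-rich benzylated rings instead of the alkene. The fallback builds unit B from the chiral pool with a bromine cap and two leaving groups of different hardness. It sets out from 19: NBS in CH2Cl2 at low temperature brominates C8 to give 8-bromo-5,7,3',4'-tetra-O-benzyl-4β-(2-ethoxyethoxy)epicatechin F1. Phenylmethanethiol with BF3·OEt2 then exchanges the C4 alkoxy group to give 4β-benzylthio-8-bromo-5,7,3',4'-tetra-O-benzylepicatechin F2. TMSOTf-mediated coupling of the C4 cation from 3 with F2, whose only free arene carbon is C6, gives the 4α→6 linked dimer with 8-bromo and 4β-benzylthio groups in its lower unit F3. AgBF4 activates the thioether of F3 in the presence of an excess of 20 to give the 8-bromo hexadeca-O-benzyl tetramer F4. Hydrogenolysis (H2, Pd(OH)2/C, Et3N) then removes the benzyl groups and the bromine, and the fallback comes back to the route at 23.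

Step 5. The C4 cation may attack ortho instead of para to the silyloxy group, which would lead to the 4→8 series, and 4 may self-condense through its own C8. The fallback lets two free hydroxyls mark the reacting carbon. It sets out from 4 and commercial phloroglucinol, which is monosilylated (TIPSCl, imidazole) to 5-(triisopropylsilyloxy)benzene-1,3-diol F5. BF3·OEt2-mediated coupling with 4 at the carbon between the two free hydroxyls, the only arene position not next to the silyl ether, gives 3-O-acetyl-tetra-O-benzylcatechin with a 4α-[2,6-dihydroxy-4-(triisopropylsilyloxy)phenyl] group F6. Benzylation of the two phenols (BnBr, K2CO3, DMF) brings the fallback back to the route at 7.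

Step 14. The dimer 20 may be attacked at C6 of either of its units instead of C8 of the upper one, and 16 may self-condense through the free arene carbons of its own units. The fallback adds the last two units one at a time, so that each bond is made to a monomer, whose C8 preference is well established. It sets out from 19, which phenylmethanethiol and BF3·OEt2 convert into 4β-benzylthio-5,7,3',4'-tetra-O-benzylepicatechin F7. TMSOTf couples 16 with F7 at C8 (the thioether is inert to the hard Lewis acid) to give the A–B–C trimer carrying a 4β-benzylthio group on unit C F8. AgBF4 then activates the thioether in the presence of an excess of 18, and the fallback comes back to the route at 21.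

**Further compounds**

F1 | step 10 | 8-bromo-5,7,3',4'-tetra-O-benzyl-4β-(2-ethoxyethoxy)epicatechin | O(Cc5ccccc5)c1cc(OCc5ccccc5)c2c(c1Br)O[C@H](c1ccc(OCc5ccccc5)c(OCc5ccccc5)c1)[C@H](O)[C@H]2OCCOCC
F2 | step 10 | 4β-benzylthio-8-bromo-5,7,3',4'-tetra-O-benzylepicatechin | O(Cc5ccccc5)c1cc(OCc5ccccc5)c2c(c1Br)O[C@H](c1ccc(OCc5ccccc5)c(OCc5ccccc5)c1)[C@H](O)[C@H]2SCc5ccccc5
F3 | step 10 | tetra-O-benzylcatechin-(4α→6)-[4β-benzylthio-8-bromo-tetra-O-benzylepicatechin] | O(Cc5ccccc5)c1cc(OCc5ccccc5)c2c(c1)O[C@H](c1ccc(OCc5ccccc5)c(OCc5ccccc5)c1)[C@@H](O)[C@@H]2c1c(OCc5ccccc5)c(Br)c2c(c1OCc5ccccc5)[C@H](SCc5ccccc5)[C@@H](O)[C@@H](c1ccc(OCc5ccccc5)c(OCc5ccccc5)c1)O2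
F4 | step 10 | hexadeca-O-benzyl tetramer with bromine at C8 of unit B, all 3-OH free | O(Cc5ccccc5)c1cc(OCc5ccccc5)c2c(c1)O[C@H](c1ccc(OCc5ccccc5)c(OCc5ccccc5)c1)[C@@H](O)[C@@H]2c1c(OCc5ccccc5)c(Br)c2c(c1OCc5ccccc5)[C@H](c1c(OCc5ccccc5)cc(OCc5ccccc5)c3c1O[C@H](c1ccc(OCc5ccccc5)c(OCc5ccccc5)c1)[C@H](O)[C@H]3c1c(OCc5ccccc5)cc(OCc5ccccc5)c3c1O[C@H](c1ccc(OCc5ccccc5)c(OCc5ccccc5)c1)[C@H](O)C3)[C@@H](O)[C@@H](c1ccc(OCc5ccccc5)c(OCc5ccccc5)c1)O2
F5 | step 5 | 5-(triisopropylsilyloxy)benzene-1,3-diol | CC(C)[Si](Oc1cc(O)cc(O)c1)(C(C)C)C(C)C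
F6 | step 5 | 3-O-acetyl-tetra-O-benzylcatechin with 4α-[2,6-dihydroxy-4-(triisopropylsilyloxy)phenyl] | O(Cc5ccccc5)c1cc(OCc5ccccc5)c2c(c1)O[C@H](c1ccc(OCc5ccccc5)c(OCc5ccccc5)c1)[C@@H](OC(C)=O)[C@@H]2c1c(O)cc(O[Si](C(C)C)(C(C)C)C(C)C)cc1O
F7 | step 14 | 4β-benzylthio-5,7,3',4'-tetra-O-benzylepicatechin | O(Cc5ccccc5)c1cc(OCc5ccccc5)c2c(c1)O[C@H](c1ccc(OCc5ccccc5)c(OCc5ccccc5)c1)[C@H](O)[C@H]2SCc5ccccc5
F8 | step 14 | dodeca-O-benzyl trimer (units A to C), 3-O-acetyl on units A and B, 4β-benzylthio on unit C | O(Cc5ccccc5)c1cc(OCc5ccccc5)c2c(c1)O[C@H](c1ccc(OCc5ccccc5)c(OCc5ccccc5)c1)[C@@H](OC(C)=O)[C@@H]2c1c(OCc5ccccc5)cc2c(c1OCc5ccccc5)[C@H](c1c(OCc5ccccc5)cc(OCc5ccccc5)c3c1O[C@H](c1ccc(OCc5ccccc5)c(OCc5ccccc5)c1)[C@H](O)[C@H]3SCc5ccccc5)[C@@H](OC(C)=O)[C@@H](c1ccc(OCc5ccccc5)c(OCc5ccccc5)c1)O2
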